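(The earlier runs and the new flask were generated by integration for substances that don't exist, noise included.)

I count product in turnovers (the turnover number): product formed per precatalyst charged. The fraction of a charge converted is then the turnovers divided by that charge, itself measured in catalyst charges.

| setting | green | Monday's | Saturday's | Thursday's |
|---|---|---|---|---|
| solid substrate | 0.025 M | 0.025 M | 0.050 M | 0.10 M |
| coupling partner | 0.34 M | 0.500 M | 0.500 M | 0.500 M |
| precatalyst | 5 mM | 5.0 mM | 5.0 mM | 5.0 mM |
| remark | run made earlier |  |  |  |
| time |  | 4.0 min | 4.0 min | 4.0 min |

green run (percent of the solid substrate charged): time / s: product / % = 12.0: 0.3; 25.0: 1.8; 40.0: 5.0; 50.0: 8.1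

(scatter of a reading: 0.3 percentage points)

- solid substrate is a solid; its amount is given per volume of the solution
- at the start none of the solid substrate is in solution
- "hardly changes" means that all values lie within two and a half points (for a concentration: within two and a half percent of the largest)

1. amount of product at the end, in percent of the solid substrate charged for Monday's, Saturday's, Thursday's, in this order
2. the shape of the row from first to last (rises all the way / rises, then falls / hardly changes / falls, then rises / falls all the way)

The green run holds 5.00 catalyst charges of solid substrate. From 25.0 s to 50.0 s its product gains 6.3 percentage points, which reads as a turnover frequency of 0.0126 /s.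

Time is the first setting. The flasks run 4.80 times as long as the green run's last reading, and a rate that kept climbing in proportion to time would give the square of that factor in product. I assume instead that the climb ends soon after that reading: the precatalyst is a finite charge and a dissolved solid has a solubility. Holding the frequency steady from the last reading gives 2.80 turnovers at the end.

The coupling partner is the second setting. Monday's has 1.47 times the green run's, and one order in it would multiply my frequency by that factor. The readings cannot test this, so I apply no factor. At one coupling partner per product, Monday's would use hardly any of its coupling partner.

The solid charge is the third setting. I assume the solution keeps the same strength whatever solid lies beneath it, so the turnovers stay the same and the fraction goes inversely with the charge. Monday's holds 5.00 catalyst charges, more than the turnovers reckoned. My row is 56.0 %, 28.0 %, 14.0 %.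

The forecast says 97 %, 90 %, 60 %, a row that falls all the way, and its ground is conditional: “if the catalyst limits the rate and the order in substrate is low, the absolute output is roughly independent of loading”. Its Thursday's is 12.0 turnovers, more than my figure.

The flasks give 49.9 % on Monday's, 25.0 % on Saturday's and 12.5 % on Thursday's: the row falls all the way.

    precatalyst → free catalyst (k = 0.380 /s)
    coupling partner + free catalyst → catalyst intermediate A (k = 83.0 /M/s)
    starting material + catalyst intermediate A → catalyst intermediate B (k = 2.40 /M/s)
    catalyst intermediate C → free catalyst + product (k = 0.790 /s)
    2 free catalyst → spent catalyst (k = 61.0 /M/s)
    catalyst intermediate B ⇌ by-product + catalyst intermediate C (K = 0.0530 M, k = 0.970 /s)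
    solid substrate ⇌ starting material, rate k7*(cs7 - [starting material]) while solid is left; crystals form when [starting material] > cs7 (solubility = 6.00 mM, k = 0.0490 /s)

At the end, starting material stands at 19.4 % of Monday's charge and 4.85 % of Thursday's, which is 0.970 and 0.970 catalyst charges. Monday's yield is 2.50 turnovers, fewer than my 2.80. Spread over Thursday's 20.0 catalyst charges, those turnovers give 12.5 %, and Thursday's stands at 12.5 %.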